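**Retrosynthetic overview**

1. Target 19 has an upper 2,3-trans-3,4-trans 4-arylflavan-3-ol and a lower all-cis flavan-3,4-diol. It is released from 18 by one hydrogenolysis (two benzyl ethers, one diphenylmethylene ketal).
2. Key disconnection: ring C of the lower unit is cut at O1–C2 and at C4a–C4, giving triol 12 and cis-epoxy aldehyde 16. The enabling feature is that this ring carries an oxygen on each sp3 carbon (O1 on C2, OH on C3, OH on C4) and is fused to a pyrogallol-derived ring A in which O1 has exactly one free ortho C–H (C4a). A phenol O/ortho-C pair can therefore be joined to a C2/C4 dielectrophile at the epoxy aldehyde oxidation level.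
3. Interflavanyl C4–C6 bond: Friedel–Crafts capture of the C4 benzylic cation of flavan-3,4-diol 11 by symmetric pyrogallol 1 (no regiochemical choice), 3,4-trans.
4. Upper ring C: the same two bonds, made in two discrete precedented steps from bromophenol 4 and trans-epoxy aldehyde 8. Both 8 and 16 come from aldehyde 5 by catalytic asymmetric epoxidation, which sets C2/C3 of each unit; C4 of each unit is relayed by substrate control.
5. Ring order: upper ring C (steps 5–6), interflavanyl bond (step 7), lower ring C (step 11). Both rings A derive from pyrogallol, both rings B from 5.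

Key step: step 11

Assumption: the (S)-diarylprolinol silyl ether and the (S,S)-salen manganese chloride are taken to give the (2S,3R)- and (2S,3S)-oxiranes, because their antipodes are associated with the (2R,3S) and (2R,3R) series for the parent cinnamyl substrates; if the sense is opposite on these substrates, the other catalyst antipode is used.

**Route**

Step 1
Reactants: 1 pyrogallol; 2 dichlorodiphenylmethane
Product: 3 ketal phenol 2,2-diphenyl-1,3-benzodioxol-4-ol
Conditions: neat melt, 160–170 °C, N2 stream
Reagents that add atoms: none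
Why: Diphenylmethylene ketal formation (double O-alkylation of one vicinal phenol pair by the gem-dichloride, a standard catechol protection) can bridge only two adjacent oxygens, so one hydroxyl stays free and becomes O1 of the upper unit.

Step 2
Reactants: 3 ketal phenol
Product: 4 bromophenol 5-bromo-2,2-diphenyl-1,3-benzodioxol-4-ol
Conditions: NBS (1.0 equiv), i-Pr2NH (10 mol %), CH2Cl2, 0 °C
Reagents that add atoms: N-bromosuccinimide, O=C1CCC(=O)N1Br
Why: Amine-catalysed ortho-selective electrophilic bromination of a phenol, the N-bromoamine being delivered by hydrogen bonding to the hydroxyl so that C5 should be substituted in preference to the para position C7.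

Step 3
Reactants: 5 4-(benzyloxy)benzaldehyde; 6 (triphenylphosphoranylidene)acetaldehyde
Product: 7 (E)-3-[4-(benzyloxy)phenyl]prop-2-enal
Conditions: toluene, 80 °C
Reagents that add atoms: none
Why: Wittig olefination with a stabilised ylide, which should give the (E)-enal by two-carbon homologation.

Step 4
Reactants: 7 (E)-enal
Product: 8 trans-epoxy aldehyde (2S,3R)-3-[4-(benzyloxy)phenyl]oxirane-2-carbaldehyde
Conditions: (S)-2-{bis[3,5-bis(trifluoromethyl)phenyl](trimethylsilyloxy)methyl}pyrrolidine (10 mol %), 35% aq. H2O2 (1.3 equiv), CH2Cl2, 25 °C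
Reagents that add atoms: hydrogen peroxide, OO
Why: Iminium-activated nucleophilic (Weitz–Scheffer-type) epoxidation of an enal, in which the silyloxydiarylmethyl group of the catalyst shields one face of the iminium ion so that both oxirane stereocentres (2S,3R, trans) are set by catalyst control.

Step 5
Reactants: 4 bromophenol; 8 trans-epoxy aldehyde
Product: 10 epoxy alcohol 5-{(R)-[(2R,3R)-3-[4-(benzyloxy)phenyl]oxiran-2-yl](hydroxy)methyl}-2,2-diphenyl-1,3-benzodioxol-4-ol (anti epimer drawn), via dilithio phenoxide 9 (not isolated)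
Conditions: n-BuLi (2.1 equiv), THF, −78 °C; then 8, −78 °C; aq. NH4Cl
Reagents that add atoms: none
Why: Bromine–lithium exchange on the lithium phenoxide followed by 1,2-addition of the aryllithium to the aldehyde at −78 °C, where the oxirane is inert; polar Felkin–Anh control should favour the anti carbinol, but either C4 epimer is usable because this centre is ionised in step 7.

Step 6
Reactants: 10 epoxy alcohol
Product: 11 flavan-3,4-diol (2S,3R,4R)-2-[4-(benzyloxy)phenyl]-7,8-(diphenylmethylenedioxy)chromane-3,4-diol (2,3-trans-3,4-cis)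
Conditions: Ti(OiPr)4 (1.5 equiv), CH2Cl2, 0 → 25 °C; aq. KNaC4H4O6
Reagents that add atoms: none
Why: Ti(OiPr)4-mediated regioselective opening of a 2,3-epoxy alcohol at the distal carbon by an oxygen nucleophile, here the tethered phenol in a 6-endo closure with inversion at the benzylic carbon, which should turn the trans-oxirane into the 2,3-trans chroman (C2 S by inversion, C3 R retained).

Step 7
Reactants: 11 flavan-3,4-diol; 1 pyrogallol (5 equiv)
Product: 12 triol (2S,3R,4S)-2-[4-(benzyloxy)phenyl]-7,8-(diphenylmethylenedioxy)-4-(2,3,4-trihydroxyphenyl)chroman-3-ol (2,3-trans-3,4-trans)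
Conditions: TsOH·H2O (10 mol %), MeCN/CH2Cl2 1:1, 0 → 25 °C, argon
Reagents that add atoms: none
Why: Acid-catalysed ionisation of the C4 benzylic alcohol (loss of water) to a cation stabilised by O1 and the para 7-oxygen, then Friedel–Crafts capture by pyrogallol at its C4 (the two activated positions are equivalent), the arene approaching the half-chair cation anti to the 3-hydroxyl to set the 3,4-trans (4S, 4β) centre whatever the C4 configuration of 11.

Step 8
Reactants: 5 4-(benzyloxy)benzaldehyde; 13 methyl bis(2,2,2-trifluoroethyl)phosphonoacetate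
Product: 14 methyl (Z)-3-[4-(benzyloxy)phenyl]prop-2-enoate
Conditions: KN(SiMe3)2, 18-crown-6, THF, −78 °C
Reagents that add atoms: none
Why: Still–Gennari modification of the Horner–Wadsworth–Emmons olefination, whose electron-poor phosphonate under dissociating conditions should give the (Z)-cinnamate kinetically.

Step 9
Reactants: 14 (Z)-ester
Product: 15 cis-glycidate methyl (2S,3S)-3-[4-(benzyloxy)phenyl]oxirane-2-carboxylate
Conditions: (S,S)-(salen)MnCl [salen = N,N′-bis(3,5-di-tert-butylsalicylidene)-1,2-cyclohexanediaminato, trivalent manganese] (5 mol %), 4-phenylpyridine N-oxide (0.25 equiv), aq. NaOCl (pH 11.3), CH2Cl2, 4 °C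
Reagents that add atoms: sodium hypochlorite, [Na+].[O-]Cl
Why: Jacobsen–Katsuki epoxidation of a cis-disubstituted conjugated olefin, the chiral salen manganese oxo species transferring oxygen to one enantioface so that both cis-oxirane stereocentres (2S,3S) are set by catalyst control.

Step 10
Reactants: 15 cis-glycidate
Product: 16 cis-epoxy aldehyde (2S,3S)-3-[4-(benzyloxy)phenyl]oxirane-2-carbaldehyde
Conditions: i-Bu2AlH (1.1 equiv), CH2Cl2, −78 °C; aq. KNaC4H4O6
Reagents that add atoms: none
Why: Partial reduction of an ester with i-Bu2AlH at −78 °C, where the tetrahedral aluminium hemiacetal (stabilised by the adjacent oxirane oxygen) survives until work-up and the non-enolisable oxirane alpha-carbon keeps its configuration.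

Step 11
Reactants: 12 triol; 16 cis-epoxy aldehyde (1.2 equiv)
Product: 18 protected dimer, via anti epoxy alcohol adduct 17 (not isolated)
Conditions: Ti(OiPr)4 (3 equiv), toluene, 25 °C, then removal of i-PrOH in vacuo; CH2Cl2, 4 Å MS, 16, −20 → 25 °C; aq. KNaC4H4O6
Reagents that add atoms: none
Why: Proposed new method: exchange of the hydroxyl protons of 12 for isopropoxytitanium gives an aryloxytitanium species whose O1-bound metal binds the aldehyde of 16 and delivers it to the only free ortho carbon (future C4a) in an ortho-specific phenoxide hydroxyalkylation (closest known type: ortho-hydroxyalkylation of magnesium or titanium phenoxides with chiral alpha-oxygenated aldehydes), after which the titanium 2,3-epoxy alkoxide of 17 is opened at its distal benzylic carbon by the same phenol oxygen (closest known type: Ti(OiPr)4-mediated distal opening of 2,3-epoxy alcohols by phenols). Ring C of the lower unit is thus closed in a 6-endo-tet epoxide opening, favoured over the 5-exo mode by the 4-benzyloxyphenyl group that stabilises positive charge at C2 and by titanium bridging the C4 alkoxide and the oxirane oxygen. C4 is set by substrate control in the C–C bond formation, because the non-chelating titanium aryloxide should attack the polar Felkin–Anh (Cornforth) conformer of the cis-epoxy aldehyde on the face away from the aryl-bearing oxirane carbon, giving the anti epoxy alkoxide that becomes the 3,4-cis diol (4R). C3 keeps the configuration of the oxirane C2 of 16 (its descriptor becomes R only through the priority rules), and C2 (R) arises by inversion of the (3S) oxirane carbon in the SN2-like closure, which converts the cis-oxirane into the 2,3-cis chroman. The step needs ortho regioselectivity (secured by the metal template, by O1 being the only pyrogallol oxygen with a free ortho position, and by the ketal and benzyl groups that silence ring A of the upper unit), anti facial selectivity (secured by the cis-aryl group of the oxirane), and inversion without ionisation at C2 (favoured by the weakly Lewis-acidic alkoxide-ligated titanium, the low temperature and the non-polar medium).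

Step 12
Reactants: 18 protected dimer
Product: 19 target (2R,3R,4R)-2-(4-hydroxyphenyl)-6-[(2S,3R,4S)-3,7,8-trihydroxy-2-(4-hydroxyphenyl)-3,4-dihydro-2H-chromen-4-yl]-3,4-dihydro-2H-chromene-3,4,7,8-tetrol
Conditions: H2 (1 atm), Pd(OH)2/C, THF/MeOH, 25 °C
Reagents that add atoms: none
Why: Catalytic hydrogenolysis of aryl benzyl ethers and of the diphenylmethylene ketal under neutral conditions, which should leave the ring C2–O1 bonds, the C4 hydroxyl, the interflavanyl bond and all six stereocentres untouched.

**Compound list**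

1 | pyrogallol (benzene-1,2,3-triol) | Oc1cccc(O)c1O | starting material
2 | dichlorodiphenylmethane | ClC(Cl)(c1ccccc1)c1ccccc1 | starting material
3 | 2,2-diphenyl-1,3-benzodioxol-4-ol | Oc1cccc2OC(c3ccccc3)(c3ccccc3)Oc12 | intermediate
4 | 5-bromo-2,2-diphenyl-1,3-benzodioxol-4-ol | Oc1c(Br)ccc2OC(c3ccccc3)(c3ccccc3)Oc12 | intermediate
5 | 4-(benzyloxy)benzaldehyde | O=Cc1ccc(OCc2ccccc2)cc1 | starting material
6 | (triphenylphosphoranylidene)acetaldehyde | O=CC=P(c1ccccc1)(c1ccccc1)c1ccccc1 | starting material
7 | (E)-3-[4-(benzyloxy)phenyl]prop-2-enal | O=C/C=C/c1ccc(OCc2ccccc2)cc1 | intermediate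
8 | (2S,3R)-3-[4-(benzyloxy)phenyl]oxirane-2-carbaldehyde (trans) | O=C[C@H]1O[C@@H]1c1ccc(OCc2ccccc2)cc1 | intermediate
9 | lithium 5-lithio-2,2-diphenyl-1,3-benzodioxol-4-olate (dilithio phenoxide) | [Li]Oc1c([Li])ccc2OC(c3ccccc3)(c3ccccc3)Oc12 | intermediate (not isolated)
10 | 5-{(R)-[(2R,3R)-3-[4-(benzyloxy)phenyl]oxiran-2-yl](hydroxy)methyl}-2,2-diphenyl-1,3-benzodioxol-4-ol (anti epimer; trans-oxirane) | O[C@H](c1ccc2OC(c3ccccc3)(c3ccccc3)Oc2c1O)[C@H]1O[C@@H]1c1ccc(OCc2ccccc2)cc1 | intermediate
11 | (2S,3R,4R)-2-[4-(benzyloxy)phenyl]-7,8-(diphenylmethylenedioxy)chromane-3,4-diol (2,3-trans-3,4-cis) | O[C@@H]1c2ccc3OC(c4ccccc4)(c4ccccc4)Oc3c2O[C@@H](c2ccc(OCc3ccccc3)cc2)[C@@H]1O | intermediate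
12 | (2S,3R,4S)-2-[4-(benzyloxy)phenyl]-7,8-(diphenylmethylenedioxy)-4-(2,3,4-trihydroxyphenyl)chroman-3-ol (2,3-trans-3,4-trans) | Oc1ccc([C@H]2c3ccc4OC(c5ccccc5)(c5ccccc5)Oc4c3O[C@@H](c3ccc(OCc4ccccc4)cc3)[C@@H]2O)c(O)c1O | intermediate
13 | methyl bis(2,2,2-trifluoroethyl)phosphonoacetate | COC(=O)CP(=O)(OCC(F)(F)F)OCC(F)(F)F | starting material
14 | methyl (Z)-3-[4-(benzyloxy)phenyl]prop-2-enoate | COC(=O)/C=C\c1ccc(OCc2ccccc2)cc1 | intermediate
15 | methyl (2S,3S)-3-[4-(benzyloxy)phenyl]oxirane-2-carboxylate (cis) | COC(=O)[C@H]1O[C@H]1c1ccc(OCc2ccccc2)cc1 | intermediate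
16 | (2S,3S)-3-[4-(benzyloxy)phenyl]oxirane-2-carbaldehyde (cis) | O=C[C@H]1O[C@H]1c1ccc(OCc2ccccc2)cc1 | intermediate
17 | triol 12 carrying, at the free position ortho to the 4-hydroxyl of its trihydroxyphenyl ring, an (R)-[(2R,3S)-3-[4-(benzyloxy)phenyl]oxiran-2-yl](hydroxy)methyl group (anti adduct; cis-oxirane) | O[C@H](c1cc([C@H]2c3ccc4OC(c5ccccc5)(c5ccccc5)Oc4c3O[C@@H](c3ccc(OCc4ccccc4)cc3)[C@@H]2O)c(O)c(O)c1O)[C@H]1O[C@H]1c1ccc(OCc2ccccc2)cc1 | intermediate (not isolated)
18 | protected dimer: lower unit (2R,3R,4R)-2-[4-(benzyloxy)phenyl]chromane-3,4,7,8-tetrol, joined at C6 to C4 of the upper unit (2S,3R,4S)-2-[4-(benzyloxy)phenyl]-7,8-(diphenylmethylenedioxy)chroman-3-ol | c1ccccc1COc1ccc([C@H]2Oc3c(cc([C@H]4c5ccc6OC(c7ccccc7)(c7ccccc7)Oc6c5O[C@@H](c5ccc(OCc6ccccc6)cc5)[C@@H]4O)c(O)c3O)[C@@H](O)[C@H]2O)cc1 | intermediate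
19 | (2R,3R,4R)-2-(4-hydroxyphenyl)-6-[(2S,3R,4S)-3,7,8-trihydroxy-2-(4-hydroxyphenyl)-3,4-dihydro-2H-chromen-4-yl]-3,4-dihydro-2H-chromene-3,4,7,8-tetrol | Oc1ccc([C@H]2Oc3c(cc([C@H]4c5ccc(O)c(O)c5O[C@@H](c5ccc(O)cc5)[C@@H]4O)c(O)c3O)[C@@H](O)[C@H]2O)cc1 | target

**Step count and risks**

Total steps: 12. Longest linear sequence: 7 steps (steps 1, 2, 5, 6, 7, 11, 12; equally steps 3, 4, 5, 6, 7, 11, 12).

Steps most likely to fail:

1. Step 11 (Proposed new method). Possible failures are:
   - ionisation at the p-alkoxybenzylic oxirane carbon before ring closure, which would erode the inversion at C2 and give the 2,3-trans epimer;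
   - competing 5-exo closure to a dihydrobenzofuran;
   - chelation-controlled (syn) addition, giving the 3,4-trans diol;
   - retention of the catechol-type product on titanium during work-up.

   Fallback (known chemistry only): it sets out from 11, 4 and 16 and comes back to the route at 19. Flavan-3,4-diol 11 is condensed (TsOH·H2O cat., MeCN/CH2Cl2, 0 → 25 °C) with bromophenol 4 in place of pyrogallol. With the ortho position blocked by bromine, the C4 cation should be taken up para to the free hydroxyl, giving the bromo 4-arylflavan-3-ol F1. Deprotonation of both hydroxyls and bromine–lithium exchange (n-BuLi, 3.1 equiv, THF, −78 °C), transmetalation with ClTi(OiPr)3 and addition to 16 (non-chelation-controlled aryltitanium addition to an alpha-oxygenated aldehyde) should give the anti epoxy alcohol F2, its regiochemistry fixed by the position of the halogen. Ti(OiPr)4 in CH2Cl2 (distal opening of a 2,3-epoxy alcohol by the tethered phenol, with inversion) should close the lower ring C to the fully protected dimer F3. Hydrogenolysis of its two benzyl ethers and two ketals (H2, Pd(OH)2/C, THF/MeOH) should give 19.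

2. Step 7. Possible failures are:
   - poor facial selectivity in the capture of the 2,3-trans C4 cation (3,4-cis coproduct);
   - a second alkylation of the pyrogallol ring;
   - acid-induced opening of ring C through the p-alkoxybenzylic C2–O1 bond.

   Fallback: it sets out from 11 and comes back at 12. Diol 11 is acetylated (Ac2O, pyridine, DMAP cat.) to the diacetate F4. Treatment with BF3·OEt2 and pyrogallol (5 equiv, CH2Cl2/1,4-dioxane, −20 °C) should ionise C4, after which the 3-acetoxy group should bridge the cation as a cis-fused acetoxonium ion; this blocks the face of the 3-oxygen, so the arene can enter only trans to it, giving the 3-O-acetyl 4β-aryl compound F5. Methanolysis (K2CO3, degassed MeOH, 0 °C, argon) should return 12.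

3. Step 9. Possible failures are cis-to-trans leakage by bond rotation in the radical intermediate, which the electron-rich aryl group stabilises, and erosion of enantiomeric purity.

   Fallback: it sets out from 14 and comes back at 16. Ester 14 is reduced (i-Bu2AlH, 2.2 equiv, CH2Cl2, −78 °C) to the (Z)-allylic alcohol F6. Sharpless asymmetric epoxidation (Ti(OiPr)4, D-(−)-diisopropyl tartrate, t-BuOOH, 4 Å MS, CH2Cl2, −20 °C) should give the cis-epoxy alcohol F7 with retention of olefin geometry. Oxidation with Dess–Martin periodinane buffered with NaHCO3 should give 16.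

Further compounds
F1 | step 11 | (2S,3R)-2-[4-(benzyloxy)phenyl]-4β-(6-bromo-7-hydroxy-2,2-diphenyl-1,3-benzodioxol-4-yl)-7,8-(diphenylmethylenedioxy)chroman-3-ol (2,3-trans-3,4-trans) | Oc1c(Br)cc([C@H]2c3ccc4OC(c5ccccc5)(c5ccccc5)Oc4c3O[C@@H](c3ccc(OCc4ccccc4)cc3)[C@@H]2O)c2OC(c3ccccc3)(c3ccccc3)Oc12
F2 | step 11 | F1 with bromine replaced by an (R)-[(2R,3S)-3-[4-(benzyloxy)phenyl]oxiran-2-yl](hydroxy)methyl group (anti epoxy alcohol; cis-oxirane) | O[C@H](c1cc([C@H]2c3ccc4OC(c5ccccc5)(c5ccccc5)Oc4c3O[C@@H](c3ccc(OCc4ccccc4)cc3)[C@@H]2O)c2OC(c3ccccc3)(c3ccccc3)Oc2c1O)[C@H]1O[C@H]1c1ccc(OCc2ccccc2)cc1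
F3 | step 11 | fully protected dimer | c1ccccc1COc1ccc([C@H]2Oc3c(cc([C@H]4c5ccc6OC(c7ccccc7)(c7ccccc7)Oc6c5O[C@@H](c5ccc(OCc6ccccc6)cc5)[C@@H]4O)c4OC(c5ccccc5)(c5ccccc5)Oc34)[C@@H](O)[C@H]2O)cc1
F4 | step 7 | (2S,3S,4R)-2-[4-(benzyloxy)phenyl]-7,8-(diphenylmethylenedioxy)chromane-3,4-diyl diacetate | CC(=O)O[C@@H]1c2ccc3OC(c4ccccc4)(c4ccccc4)Oc3c2O[C@@H](c2ccc(OCc3ccccc3)cc2)[C@@H]1OC(C)=O
F5 | step 7 | 3-O-acetate of 12: (2S,3R,4S)-2-[4-(benzyloxy)phenyl]-7,8-(diphenylmethylenedioxy)-4-(2,3,4-trihydroxyphenyl)chroman-3-yl acetate | Oc1ccc([C@H]2c3ccc4OC(c5ccccc5)(c5ccccc5)Oc4c3O[C@@H](c3ccc(OCc4ccccc4)cc3)[C@@H]2OC(C)=O)c(O)c1O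
F6 | step 9 | (Z)-3-[4-(benzyloxy)phenyl]prop-2-en-1-ol | OC/C=C\c1ccc(OCc2ccccc2)cc1
F7 | step 9 | [(2R,3S)-3-[4-(benzyloxy)phenyl]oxiran-2-yl]methanol (cis) | OC[C@H]1O[C@H]1c1ccc(OCc2ccccc2)cc1
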